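## The problem

Target 11 is a 2-aryl-3-(hydroxymethyl)-2,3-dihydrobenzofuran. Ring A (the benzo ring, C3a to C7a) is fused to ring B (O1, C2, C3); ring C (3,4,5-trimethoxyphenyl) sits on C2, the one-carbon arm C9 (CH2OH) on C3, and an (E)-3-hydroxyprop-1-enyl chain on C5, para to O1. The only stereocentres are the neighbours C2 (R) and C3 (S), with ring C and C9 trans. While C9 is held at the ester level, C3 is enolisable and trans is the thermodynamic arrangement, so only C2 needs absolute control and it then decides C3. C2 is a benzylic aryl ether beside an electron-rich arene: acid ionises it and quinone-type oxidants dehydrogenate ring B. The cinnamyl alcohol tolerates neither hydrogenation nor acid, so the chain must be attached after any reduction of ring B and both alcohols are best released last. The enabling feature is that C2 and C3 each carry an aryl group (ring C and ring A) and are therefore the two carbons of a diarylalkyne, that O1 is an ortho phenol oxygen on ring A, and that C9 is a single carbon at an oxidation level that CO can deliver. Oxypalladation of that alkyne with carbonylative capture closes ring B and installs C9 in one operation. The price is that ring B is formed as an aromatic furan, so both stereocentres must come from reduction of a tetrasubstituted C2=C3 bond; this is the part of the plan that needs the most care.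

## Retrosynthesis

Both primary alcohols of 11 are traced back to methyl esters in diester 10. No skeletal bond is cut. This keeps the acid- and hydrogenation-sensitive allylic alcohol out of the route until the last step and leaves C3 next to a carbonyl group for as long as its configuration has to be adjusted. The forward reaction must reduce the cinnamate in the 1,2-sense and take the C3 ester to the alcohol without pausing at the aldehyde.

In 10 the bond between C5 and the side chain is cut, giving aryl bromide 8 and methyl acrylate 9 for a Heck reaction. The neighbouring option, olefination of a C5 aldehyde, would need a formyl group that cannot pass unprotected through the reduction of ring B. A bromide is inert in every earlier step and is addressed only when wanted. The precursor is three carbons simpler, and the forward step needs only the E selectivity that the Heck reaction supplies by mechanism.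

The trans ester 8 is traced to its cis isomer 7 (epimerisation at C3), and 7 to the flat, achiral benzofuran 6 by removal of the hydrogens at C2 and C3. Against a dissolving-metal reduction, which would give the trans ester directly but as a racemate, catalytic hydrogenation offers enantiocontrol. Because C3 is corrected afterwards, the catalyst only has to choose the face at C2. This is the one operation without direct precedent, and a racemic reduction with resolution is held in reserve.

Benzofuran ester 6 is cut at O1–C2 and C3–C9, giving alkynylphenol 5, CO and methanol. Closing ring B by O1–C2 alone (cycloisomerisation) would leave C3 bare and require a separate acylation. Here the C3–palladium bond formed in the cyclisation is used at once to attach C9 at the ester level. The precursor has one ring and two skeletal bonds fewer and no stereochemistry. The forward reaction needs chemoselectivity only: carbonylation before protodepalladation, and an untouched C–Br bond.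

Alkynylphenol 5 is traced to its acetate 4. In 4 the bond between ring A and the alkyne (the future C3–C3a bond) is cut, giving iodide 2 and commercial arylacetylene 3 for a Sonogashira coupling. Cutting on the ring C side instead would need a less accessible 2-ethynylphenol. Iodide 2 is the acetate of commercial 4-bromo-2-iodophenol 1. The acetate prevents cyclisation to a 3-unsubstituted benzofuran during coupling, and the iodide/bromide pair gives site selectivity at room temperature.

## Roads not taken

Alternative 1: Ring A is taken apart into three alkynes (bonds C3a–C7a, C4–C5 and C6–C7).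
- Forward step: the tethered diyne A1, a silyl-capped ynol ether carrying both stereocentres on its tether, is combined with the enyne A2 under Cp*RuCl(cod). The (2+2+2) cyclotrimerisation closes ring A and ring B at once to give A3.
- Merits: C2 and C3 are fixed on an acyclic precursor by established asymmetric chemistry before any ring exists, and the trans relationship is never in doubt. In this respect the road is better than the chosen plan.
- Weak points: A1 is a benzylic alkynyl ether, a class prone to sigmatropic rearrangement and ketene formation on warming, and it takes many steps to make. The third alkyne must insert with the right regiochemistry, which is why the bulky silyl group is placed on C7. The alkene of A2 is a competing π-ligand. A3 still needs removal of an aryl–silicon bond and two silyl ethers.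
- Comparison: the chosen plan sets against the secure stereochemistry of this road its brevity (eight steps from three commercial compounds), a key step with close precedent on 2-(arylethynyl)phenols, and a known fallback for the stereochemical step.

Alternative 2: C3–C9 and the C2–ring C bond are cut together.
- Forward step: the benzofuran-2-yl(aryl)boronate complex A4 is attacked at C3 by a chiral allylpalladium species generated from allyl acetate A5, Pd2(dba)3 and a chiral bisphosphine. Ring C migrates from boron to C2 on the opposite face to give A6.
- Merits: one catalytic enantioselective step forms two carbon–carbon bonds and gives the trans arrangement directly, with no epimerisation. If it worked on this substrate it would be more elegant than hydrogenation followed by equilibration.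
- Weak points: A6 carries boron on C2, which must be replaced by hydrogen with retention at a tertiary, benzylic, oxygen-bearing centre; any loss of fidelity there erodes C2. The allyl group is two carbons too long, so isomerisation, oxidative cleavage and reduction are needed before the side chain can be introduced. The C5–Br bond competes for zerovalent palladium. This dearomative coupling is better established for indolyl than for benzofuranyl boronates.
- Comparison: the chosen plan brings C9 in with the right carbon count and oxidation level and needs four steps after its key step against at least six here. It concedes that its own enantioselective step is no better precedented.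

Alternative 3: Ring A is cut at C3a–C4 and C5–C6.
- Forward step: the 5-vinyl-2,3-dihydrofuran A7, made from a lactone that already holds both stereocentres, adds methyl propiolate A8 in a Diels–Alder reaction. The cyclohexadiene is dehydrogenated in the same flask by a quinone oxidant to give A9.
- Merits: the stereocentres are again set early by reliable chemistry, and the ring oxygen on the diene steers the ester to C5. On stereochemical security this road is ahead of the chosen plan.
- Weak points: the diene terminus C3a is fully substituted and next to the C3 stereocentre, so the cycloaddition needs forcing. A7 is an acid-labile cyclic enol ether. The oxidant that aromatises ring A is the type that also dehydrogenates 2-aryl-2,3-dihydrobenzofurans to benzofurans, which would erase both stereocentres. The C5 ester of A9 needs a further reduction, olefination and reduction sequence, plus desilylation.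
- Comparison: the chosen plan never exposes the finished dihydrofuran to an oxidant and uses C5–Br directly for the side chain. It accepts a harder stereochemical step in exchange.

Key step: step 4

Assumption: the facial sense of the iridium catalyst on this substrate class cannot be predicted from structure. Both enantiomers of the ligand are taken as available, and the one that delivers the 2R configuration is used.

## Route

Step 1
Reactants: 1 4-bromo-2-iodophenol
Product: 2 4-bromo-2-iodophenyl acetate
Conditions: Ac2O, pyridine, DMAP (cat.), CH2Cl2, 0 °C to rt
Reagents that add atoms: acetic anhydride, CC(=O)OC(C)=O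
Why: O-Acylation of a phenol under nucleophilic catalysis. The acetate masks the ortho oxygen so that the coupling in step 2 cannot be followed by metal-induced cyclisation to a 3-unsubstituted benzofuran.

Step 2
Reactants: 2 4-bromo-2-iodophenyl acetate; 3 5-ethynyl-1,2,3-trimethoxybenzene
Product: 4 4-bromo-2-[(3,4,5-trimethoxyphenyl)ethynyl]phenyl acetate
Conditions: PdCl2(PPh3)2 (2 mol %), CuI (4 mol %), Et3N, THF, rt, degassed
Reagents that add atoms: none
Why: Sonogashira coupling. Oxidative addition to C–I is far faster than to C–Br at room temperature, so the bromide should be retained; exclusion of oxygen suppresses alkyne homocoupling.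

Step 3
Reactants: 4 4-bromo-2-[(3,4,5-trimethoxyphenyl)ethynyl]phenyl acetate
Product: 5 4-bromo-2-[(3,4,5-trimethoxyphenyl)ethynyl]phenol
Conditions: K2CO3 (0.3 equiv), MeOH/THF, 0 °C
Reagents that add atoms: none
Why: Base-catalysed methanolysis (transesterification) of an aryl acetate. Low temperature, substoichiometric carbonate and metal-free substrate should keep the phenoxide from closing onto the alkyne.

Step 4
Reactants: 5 4-bromo-2-[(3,4,5-trimethoxyphenyl)ethynyl]phenol
Product: 6 methyl 5-bromo-2-(3,4,5-trimethoxyphenyl)-1-benzofuran-3-carboxylate
Conditions: PdI2 (2 mol %), KI (20 mol %), CO/air 4:1 (20 atm), MeOH, 80 °C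
Reagents that add atoms: carbon monoxide, [C-]#[O+]; methanol, CO
Why: Palladium-catalysed oxidative heterocyclisation with alkoxycarbonylation of a 2-alkynylphenol, a known route to benzofuran-3-carboxylates. Divalent palladium (as [PdI4]2−, from PdI2 and KI) coordinates the diarylalkyne, and the phenol oxygen adds anti to the metal at the alkyne carbon bearing ring C, forming O1–C2 and closing ring B in a 5-endo-dig mode. The C3–palladium bond then inserts CO and the acylpalladium iodide is cleaved by methanol, forming C3–C9 as the methyl ester and releasing zerovalent palladium and HI. Oxygen converts HI into I2 and water, and I2 returns the metal to the divalent state. No stereocentre is formed. Carbonylation must outrun protodepalladation of the C3–palladium bond, which the CO pressure and the low standing concentration of HI should secure. The C5–Br bond must survive, which is expected because zerovalent palladium here carries no donor ligand and is short-lived under the oxidising conditions. Regiochemistry is not in question, since only attack at the distal alkyne carbon gives an unstrained ring.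

Step 5
Reactants: 6 methyl 5-bromo-2-(3,4,5-trimethoxyphenyl)-1-benzofuran-3-carboxylate
Product: 7 methyl (2R,3S)-5-bromo-2-(3,4,5-trimethoxyphenyl)-2,3-dihydro-1-benzofuran-3-carboxylate (cis)
Conditions: [Ir(cod)(L)][B(C6H3(CF3)2)4] (2 mol %; L = one enantiomer of 2-phenyl-5,6,7,8-tetrahydroquinolin-8-yl di-tert-butylphosphinite), H2 (80 bar), CH2Cl2, 40 °C
Reagents that add atoms: none
Why: Proposed new method: enantioselective hydrogenation of a 2-aryl-3-alkoxycarbonyl benzofuran. The closest known reaction type is iridium N,P-catalysed asymmetric hydrogenation of 2- or 3-monosubstituted benzofurans, of tetrasubstituted olefins and of ester-conjugated olefins. The cationic iridium dihydride should bind the weakly aromatic, enol-ether-like C2=C3 bond and deliver both hydrogens to one face by migratory insertion and reductive elimination (syn addition, hence cis), with the chiral pocket distinguishing the face by the fused ring A on one side and ring C on the other. Only the configuration at C2 (R, catalyst control) matters because C3 is corrected in step 6; aryl bromides are tolerated by this catalyst class.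

Step 6
Reactants: 7 methyl (2R,3S)-5-bromo-2-(3,4,5-trimethoxyphenyl)-2,3-dihydro-1-benzofuran-3-carboxylate
Product: 8 methyl (2R,3R)-5-bromo-2-(3,4,5-trimethoxyphenyl)-2,3-dihydro-1-benzofuran-3-carboxylate (trans)
Conditions: NaOMe (0.3 equiv), MeOH, 0 °C to rt
Reagents that add atoms: none
Why: Base-mediated epimerisation α to an ester through the enolate (thermodynamic equilibration), with C2 directing C3 to the trans arrangement in which ring C and the ester are on opposite faces. C2 should be untouched because the enolate π system is orthogonal to the in-plane C2–O1 bond, so ring opening by β-elimination (the reverse of a 5-endo-trig closure) is stereoelectronically disfavoured; matching alkoxide and ester exclude transesterification.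

Step 7
Reactants: 8 methyl (2R,3R)-5-bromo-2-(3,4,5-trimethoxyphenyl)-2,3-dihydro-1-benzofuran-3-carboxylate; 9 methyl acrylate
Product: 10 methyl (2R,3R)-5-[(1E)-3-methoxy-3-oxoprop-1-en-1-yl]-2-(3,4,5-trimethoxyphenyl)-2,3-dihydro-1-benzofuran-3-carboxylate
Conditions: Pd2(dba)3 (1.5 mol %), [HP(t-Bu)3]BF4 (6 mol %), Cy2NMe (1.2 equiv), dioxane, 50 °C
Reagents that add atoms: none
Why: Mizoroki–Heck reaction. The electron-rich aryl bromide is activated by tri-tert-butylphosphine-ligated zerovalent palladium, and syn insertion followed by syn β-hydride elimination gives the E cinnamate. The hindered amine at 50 °C should not enolise the C3 ester.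

Step 8
Reactants: 10 methyl (2R,3R)-5-[(1E)-3-methoxy-3-oxoprop-1-en-1-yl]-2-(3,4,5-trimethoxyphenyl)-2,3-dihydro-1-benzofuran-3-carboxylate
Product: 11 (2E)-3-[(2R,3S)-3-(hydroxymethyl)-2-(3,4,5-trimethoxyphenyl)-2,3-dihydro-1-benzofuran-5-yl]prop-2-en-1-ol
Conditions: i-Bu2AlH (6 equiv), CH2Cl2, −78 to −20 °C; aq. potassium sodium tartrate
Reagents that add atoms: none
Why: Hydride reduction of both esters with DIBAL-H, which reduces cinnamates in the 1,2-sense to allylic alcohols. Excess reagent at low temperature should keep the C3 aldehyde-level intermediate bound as its aluminium hemiacetal until it is reduced, so C3 is not epimerised. The descriptor at C3 changes from R to S only because CH2OH ranks below C2 whereas the ester ranked above it.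

## Compound list

1 | 4-bromo-2-iodophenol | Oc1ccc(Br)cc1I | starting material
2 | 4-bromo-2-iodophenyl acetate | CC(=O)Oc1ccc(Br)cc1I | intermediate
3 | 5-ethynyl-1,2,3-trimethoxybenzene | COc1cc(C#C)cc(OC)c1OC | starting material
4 | 4-bromo-2-[(3,4,5-trimethoxyphenyl)ethynyl]phenyl acetate | COc1cc(C#Cc2cc(Br)ccc2OC(C)=O)cc(OC)c1OC | intermediate
5 | 4-bromo-2-[(3,4,5-trimethoxyphenyl)ethynyl]phenol | COc1cc(C#Cc2cc(Br)ccc2O)cc(OC)c1OC | intermediate
6 | methyl 5-bromo-2-(3,4,5-trimethoxyphenyl)-1-benzofuran-3-carboxylate | COC(=O)c1c(-c2cc(OC)c(OC)c(OC)c2)oc2ccc(Br)cc12 | intermediate
7 | methyl (2R,3S)-5-bromo-2-(3,4,5-trimethoxyphenyl)-2,3-dihydro-1-benzofuran-3-carboxylate (cis) | COc1cc([C@@H]2Oc3ccc(Br)cc3[C@@H]2C(=O)OC)cc(OC)c1OC | intermediate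
8 | methyl (2R,3R)-5-bromo-2-(3,4,5-trimethoxyphenyl)-2,3-dihydro-1-benzofuran-3-carboxylate (trans) | COc1cc([C@@H]2Oc3ccc(Br)cc3[C@H]2C(=O)OC)cc(OC)c1OC | intermediate
9 | methyl acrylate | C=CC(=O)OC | starting material
10 | methyl (2R,3R)-5-[(1E)-3-methoxy-3-oxoprop-1-en-1-yl]-2-(3,4,5-trimethoxyphenyl)-2,3-dihydro-1-benzofuran-3-carboxylate | COc1cc([C@@H]2Oc3ccc(/C=C/C(=O)OC)cc3[C@H]2C(=O)OC)cc(OC)c1OC | intermediate
11 | (2E)-3-[(2R,3S)-3-(hydroxymethyl)-2-(3,4,5-trimethoxyphenyl)-2,3-dihydro-1-benzofuran-5-yl]prop-2-en-1-ol | COc1cc([C@@H]2Oc3ccc(/C=C/CO)cc3[C@H]2CO)cc(OC)c1OC | target

## Step count and least certain steps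

Total step count: 8. Longest linear sequence: 8 steps (1 to 11); 3 and 9 are commercial and enter at steps 2 and 7.

**Step 5 (proposed new method).**
- What may go wrong: hydrogen uptake may be slow or absent at a tetrasubstituted, ester-conjugated double bond inside a furan; facial discrimination at C2 may be poor; slow hydrodebromination may set in at long reaction times.
- Fallback (known chemistry): the fallback sets out from 6. Dissolving-metal conjugate reduction with Mg turnings in MeOH/THF at 0 °C, a known reduction of 2-arylbenzofuran-3-carboxylates, should give the thermodynamic trans ester directly as a racemate, racemic methyl trans-5-bromo-2-(3,4,5-trimethoxyphenyl)-2,3-dihydro-1-benzofuran-3-carboxylate F1. The reaction is kept cold and stopped at full conversion to limit reductive loss of bromine. The enantiomers of F1 are then separated by preparative chromatography on a polysaccharide chiral stationary phase. The (2R,3R) enantiomer is 8, where the route is rejoined; step 6 is no longer needed. Half of the material is lost.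

**Step 4 (key step).**
- What may go wrong: protodepalladation of the C3–palladium intermediate may outrun CO insertion, giving cycloisomerisation without C9; slow carbonylation at the C–Br bond is a lesser risk.
- Fallback: the fallback sets out from 5 and separates the two bond formations. Iodocyclisation (I2, NaHCO3, MeCN, rt) forms O1–C2 in the same 5-endo-dig sense and leaves iodine on C3, giving 5-bromo-3-iodo-2-(3,4,5-trimethoxyphenyl)-1-benzofuran F2. Iodine–magnesium exchange with i-PrMgCl·LiCl in THF at −40 °C, much faster at C3–I than at C5–Br, gives [5-bromo-2-(3,4,5-trimethoxyphenyl)-1-benzofuran-3-yl]magnesium chloride F3. F3 is added to excess methyl chloroformate to form C3–C9, and the route is rejoined at 6.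

**Step 7.**
- What may go wrong: oxidative addition to the electron-rich bromide may be slow, forcing temperatures at which the amine base begins to erode C3 or at which palladium hydride re-addition shifts the new double bond.
- Fallback: the fallback sets out from 8 and uses a base-free Stille coupling with (E)-3-(tributylstannyl)prop-2-en-1-ol (Pd(PPh3)4, toluene, 100 °C). This brings in the side chain already at the alcohol level and gives methyl (2R,3R)-5-[(1E)-3-hydroxyprop-1-en-1-yl]-2-(3,4,5-trimethoxyphenyl)-2,3-dihydro-1-benzofuran-3-carboxylate F4. Reduction of the one remaining ester with LiBH4 in THF rejoins the route at 11, bypassing 10.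

**Step 8.**
- What may go wrong: incomplete reduction at C3 may leave aldehyde-level material that epimerises or loses the ring oxygen by β-elimination on work-up; conjugate reduction of the cinnamate may compete.
- Fallback: the fallback sets out from 8 and changes the order so that the two esters are never reduced together. LiBH4 in THF reduces the C3 ester first, giving [(2R,3S)-5-bromo-2-(3,4,5-trimethoxyphenyl)-2,3-dihydro-1-benzofuran-3-yl]methanol F5. The Heck reaction with 9 under the conditions of step 7 gives methyl (2E)-3-[(2R,3S)-3-(hydroxymethyl)-2-(3,4,5-trimethoxyphenyl)-2,3-dihydro-1-benzofuran-5-yl]prop-2-enoate F6. DIBAL-H then has only the cinnamate to reduce, and the route is rejoined at 11.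

## Further compounds

F1 | step 5 | racemic methyl trans-5-bromo-2-(3,4,5-trimethoxyphenyl)-2,3-dihydro-1-benzofuran-3-carboxylate (1:1 mixture of the 2R,3R and 2S,3S enantiomers) | COc1cc([C@@H]2Oc3ccc(Br)cc3[C@H]2C(=O)OC)cc(OC)c1OC.COc1cc([C@H]2Oc3ccc(Br)cc3[C@@H]2C(=O)OC)cc(OC)c1OC
F2 | step 4 | 5-bromo-3-iodo-2-(3,4,5-trimethoxyphenyl)-1-benzofuran | COc1cc(-c2oc3ccc(Br)cc3c2I)cc(OC)c1OC
F3 | step 4 | [5-bromo-2-(3,4,5-trimethoxyphenyl)-1-benzofuran-3-yl]magnesium chloride | COc1cc(-c2oc3ccc(Br)cc3c2[Mg]Cl)cc(OC)c1OC
F4 | step 7 | methyl (2R,3R)-5-[(1E)-3-hydroxyprop-1-en-1-yl]-2-(3,4,5-trimethoxyphenyl)-2,3-dihydro-1-benzofuran-3-carboxylate | COc1cc([C@@H]2Oc3ccc(/C=C/CO)cc3[C@H]2C(=O)OC)cc(OC)c1OC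
F5 | step 8 | [(2R,3S)-5-bromo-2-(3,4,5-trimethoxyphenyl)-2,3-dihydro-1-benzofuran-3-yl]methanol | COc1cc([C@@H]2Oc3ccc(Br)cc3[C@H]2CO)cc(OC)c1OC
F6 | step 8 | methyl (2E)-3-[(2R,3S)-3-(hydroxymethyl)-2-(3,4,5-trimethoxyphenyl)-2,3-dihydro-1-benzofuran-5-yl]prop-2-enoate | COc1cc([C@@H]2Oc3ccc(/C=C/C(=O)OC)cc3[C@H]2CO)cc(OC)c1OC
A1 | alternative 1 | (1R,2S)-2-(tert-butyldimethylsilyloxymethyl)-1-(3,4,5-trimethoxyphenyl)but-3-yn-1-yl (triisopropylsilyl)ethynyl ether | COc1cc([C@@H]([C@@H](C#C)CO[Si](C)(C)C(C)(C)C)OC#C[Si](C(C)C)(C(C)C)C(C)C)cc(OC)c1OC
A2 | alternative 1 | (E)-tert-butyldimethyl(pent-2-en-4-yn-1-yloxy)silane | C#C/C=C/CO[Si](C)(C)C(C)(C)C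
A3 | alternative 1 | (2R,3S)-trans-7-triisopropylsilyl-2-(3,4,5-trimethoxyphenyl)-2,3-dihydrobenzofuran with the C9 and side-chain alcohols as tert-butyldimethylsilyl ethers | COc1cc([C@@H]2Oc3c([Si](C(C)C)(C(C)C)C(C)C)cc(/C=C/CO[Si](C)(C)C(C)(C)C)cc3[C@H]2CO[Si](C)(C)C(C)(C)C)cc(OC)c1OC
A4 | alternative 2 | lithium (5-bromo-1-benzofuran-2-yl)(3,4,5-trimethoxyphenyl)pinacolatoborate | [Li+].COc1cc([B-]2(c3cc4cc(Br)ccc4o3)OC(C)(C)C(C)(C)O2)cc(OC)c1OC
A5 | alternative 2 | allyl acetate | C=CCOC(C)=O
A6 | alternative 2 | (2R,3R)-3-allyl-5-bromo-2-(pinacolboryl)-2-(3,4,5-trimethoxyphenyl)-2,3-dihydro-1-benzofuran (aryl and allyl trans) | COc1cc([C@]2(B3OC(C)(C)C(C)(C)O3)Oc3ccc(Br)cc3[C@H]2CC=C)cc(OC)c1OC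
A7 | alternative 3 | (2R,3S)-3-(tert-butyldimethylsilyloxymethyl)-2-(3,4,5-trimethoxyphenyl)-5-vinyl-2,3-dihydrofuran | COc1cc([C@@H]2OC(C=C)=C[C@H]2CO[Si](C)(C)C(C)(C)C)cc(OC)c1OC
A8 | alternative 3 | methyl propiolate | C#CC(=O)OC
A9 | alternative 3 | methyl (2R,3S)-trans-3-(tert-butyldimethylsilyloxymethyl)-2-(3,4,5-trimethoxyphenyl)-2,3-dihydro-1-benzofuran-5-carboxylate | COc1cc([C@@H]2Oc3ccc(C(=O)OC)cc3[C@H]2CO[Si](C)(C)C(C)(C)C)cc(OC)c1OC
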